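Monday's run ends with G, E and Q summing to less than the D charged; percent counts D units, so I take that gap as X.

the same everywhere: D 0.085 M
- Sunday's: Z 0.47 equiv; run made earlier
- Monday's: Z 5.2 equiv; run made earlier
- cedar: Z 0.800 equiv; time 10 min
- elm: Z 1.50 equiv; time 10 min
- maple: Z 3.00 equiv; time 10 min
- ash: Z 6.00 equiv; time 10 min

| run | time / min | G / % | E / % | Q / % |
|---|---|---|---|---|
| Sunday's | 1.33 | 10 | 13 | 15 |
| Sunday's | 3.00 | 15 | 19 | 25 |
| Sunday's | 4.00 | 16 | 22 | 24 |
| Sunday's | 6.00 | 19 | 29 | 28 |
| Sunday's | 8.00 | 17 | 30 | 27 |
| Sunday's | 10.0 | 19 | 35 | 30 |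
| Monday's | 0.500 | 42 | 2 | 1 |
| Monday's | 1.50 | 65 | 5 | 9 |
| Monday's | 3.00 | 68 | 9 | 8 |
| Monday's | 4.00 | 66 | 8 | 6 |
| Monday's | 6.00 | 64 | 9 | 7 |
| Monday's | 8.00 | 62 | 8 | 5 |
| Monday's | 10.0 | 60 | 6 | 7 |

(readings scatter by 1.5 percentage points)

- percent here means D units held: one Q counts as two
- a reading or a percentage of G counts all its forms, free or not
- "hardly changes" means that all values lie within two and a half points (for a concentration: within two and a half percent of the largest)

- share of G in all that became G or E or Q or X for cedar, elm, maple, ash, in this order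
- the shape of the row from first to last (falls, then rises / hardly changes / falls all the way / rises all the way / rises, then falls)

I split the asked share into two factors:

share = f × c

Here f is G over G plus X, and c is the part of the reacted D that reached G or X. I get c from r, the ratio of G plus X to E plus Q, my selectivity factor, which I take as proportional to the equivalents of Z.

Which readings must be good? Monday's E plus Q reads 13.0 % at 10.0 min and 16.0 % at 6.00 min. That gap moves c by 6 percentage points in cedar but 2.7 points in ash, so the side reading counts at low charge. G moves 2 points between Monday's last rows, and f scales the whole row by that error. The D charge of 0.085 M and the time of 10 min match Monday's last row, so I need no law for either.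

Now the numbers, from Monday's last row:

f = 0.690

r at 5.2 equiv = 6.69

I carry unchanged to each flask this kept fraction, G over G plus X at the asked time, and share = f × r/(1 + r) gives:

cedar 35.0 %, elm 45.4 %, maple 54.8 %, ash 61.1 %

My row climbs at each step .

The forecast differs, with 32 %, 50 %, 65 %, 58 % and the shape "rises, then falls", on its ground of “loss to X, which grows with Z”.

The flask gives 30.8 %, 43.2 %, 54.1 %, 64.1 %: rises all the way.

    L ⇌ G, rate k1*(cs1 - [G]) while solid is left; crystals form when [G] > cs1 (solubility = 46.0 mM, k = 0.0830 s⁻¹)
    D → E (k = 0.00170 s⁻¹)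
    2 D → Q (k = 0.0180 M⁻¹ s⁻¹)
    G ⇌ X (K = 0.450, k = 0.00410 s⁻¹)
    D + Z → G (k = 0.0510 M⁻¹ s⁻¹)

The reverse step, X to G, is the main reason for ash's share: taken away, that share falls from 64.1 % to 9.32 %. In cedar, G's forward half-life to X, 2.8 min, is short against 10 min, yet G stands at 28.9 % and X at 12.5 % by then. Multiplying f by each flask's own part reaching G or X gives 60.9 % for ash and 30.4 % for cedar, where removing the step takes the share from 30.8 % to 8.33 %.

The runs are simulated from invented constants; noise was put on by code.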